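## The problem

Compound 17 is a flavanone: a chroman-4-one whose benzo ring A carries five contiguous substituents (the ring oxygen O1 on C8a, the acyl carbon C4 on C4a, a free hydroxyl on C5, methoxy groups on C6 and C7) and a single hydrogen on C8. Ring C holds the only stereocentre, C2 (S), which bears the 3,4-dimethoxyphenyl ring B. No second stereocentre exists to relay from, so C2 must be set by a catalyst. It must then be protected from its own lability: it is benzylic, bonded to the aryl ether oxygen and β to the ketone, so base, strong acid or long heating can open ring C to the hydroxychalcone and reclose it without control. The second task is to tell one phenol oxygen from the neighbouring methyl ethers, which is easiest if O5 never carries a methyl group. The electron-rich ring A argues against late oxidations, and the intermediates on the way (enol ethers, allylic alcohols, cyclobutenones) are acid-sensitive. The feature that opens the route is that C5, C6, C7 and C8 form a four-carbon run bearing O, OMe, OMe and H, which is the pattern of a 2,3-dimethoxycyclobut-2-enone with one hydrogen at its sp3 carbon. The other two ring A carbons, C4a and C8a, are the C5=C6 enol ether carbons of a 2-aryl-2,3-dihydropyran-4-one that already contains O1, C2, C3 and the C4 ketone. Ring A can therefore be grown onto a preformed chiral ring C through one new bond, C4a–C5, with the phenol arising free.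

## Retrosynthesis

**17 to 14.** The C4a–C5 bond is cut in the sense of a retro-6π electrocyclisation (through dienone 16 and dienylketene 15), and the ketene is folded back into the four-membered ring of cyclobutenone 14. Against an oxa-Michael closure of ring C, this keeps C2 away from the most reversible bond of the molecule. Against acylation of a preformed arene, it avoids any need to distinguish five oxygens on ring A. Precursor 14 has no ring A and consists of two small units. The forward reaction must be neutral and purely thermal. C4 is kept as the free ketone rather than as a ketal for three reasons: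
- a ketal cannot be made directly from a vinylogous ester such as 4, because alcohols add to C6 instead;
- the enone C5=C6 bond is a competent terminus for the ring closure;
- the carbonyl places the C4a hydrogen of 16 between two carbonyls, so aromatisation is fast and 17 is formed without a deprotection.

**14 to 10 and 13.** The bond between the cyclobutenone CH and pyranone C6 (the future C8–C8a bond) is cut as a Stille coupling of stannyl enone 10 with chlorocyclobutenone 13. The neighbouring option, adding a C6-metalated pyran to the carbonyl of squarate 11, would leave a hydroxyl on the future C8 that must later be removed. Chloride 13 already carries the hydrogen. The coupling must run at room temperature so that 14 can be handled before it is heated.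

**13 to 11.** Chloride 13 comes from alcohol 12 by neutral deoxychlorination, and 12 from dimethyl squarate 11 by mono-reduction. Both are functional-group changes on a commercial four-carbon unit that carries both methoxy groups of ring A.

**10 to 6.** The C6–Sn bond is traced to metalation of an enol ether, which the C4 ketone would not survive. The carbonyl is therefore stored for four steps as a silyl ether: stannyl enone 10 from alcohol 9 by oxidation, 9 from silyl ether 8 by fluoride, and 8 from enol ether 6 by metalation (vinylpotassium 7) and tin quench. This detour is the price of keeping C4 at the ketone level in the key step; each step is routine and the temporary C4 centre is erased in 10.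

**6 to 4.** Silyl ether 6 comes from allylic alcohol 5 and this from dihydropyranone 4 by 1,2-reduction.

**4 to 1 and 2.** The C2–C3 and O1–C6 bonds of 4 are cut as a catalytic asymmetric hetero-Diels–Alder reaction of 3,4-dimethoxybenzaldehyde 1 with siloxydiene 2 (through aldol adduct 3). This single step builds ring C and sets C2 from two commercial compounds.

## Roads not taken

**Alternative 1:** The cut is the C3–C4 bond, at the level of a C3=C4 enol ether. Diene A2, an (S)-1-arylallyl aryl ether with an ortho 1-(silyloxy)vinyl group, would undergo ring-closing metathesis with a ruthenium alkylidene such as the second-generation Grubbs catalyst to give silyl enol ether A1. Desilylation would give the C5 methyl ether A3, and chelation-directed demethylation with BCl3 would give 17.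
- Merits: ring A is bought with all its oxygens, no tin is used, and the final demethylation next to the carbonyl is dependable.
- Weak points: the stereocentre of A2 is benzylic, allylic and bonded to an aryloxy leaving group. It can ionise, undergo an aromatic Claisen shift into the free ortho position at the temperatures a hindered enol ether metathesis needs, or be isomerised by ruthenium hydrides. Making A2 enantiopure requires an SN2 etherification of an electron-rich benzylic allylic carbinol by a hindered phenol, where SN1 and SN2' paths compete. A1 is a 2H-chromene and can racemise by reversible oxa-6π ring opening. Metathesis onto a 1,1-disubstituted silyl enol ether beside an ortho methoxy group is slow.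
- Comparison: the length is similar, and this road is better in reagent cost and needs no protection and redox detour. The chosen plan sets against this a stereocentre held in a saturated ring throughout and a C5 hydroxyl that needs no demethylation.

**Alternative 2:** The cuts are O1–C2 and C3–C4. Acid dehydration of benzylic alcohol A5 would give an ortho-quinone methide, which a chiral phosphoric acid would steer into a (4+2) cycloaddition with styrene A6 to give chroman A4 and set C2.
- Merits: this is the shortest road. A6 is commercial, A5 is close to commercial material, and one catalytic step builds ring C and the stereocentre.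
- Weak points: A4 has a methylene at C4. Oxidising it to the ketone A3 must spare the C2 hydrogen, which is benzylic and α to oxygen and at least as prone to abstraction; attack there erases the stereocentre or leads toward flavone-type products. Ring A itself is oxidisable, and A3 still needs demethylation to 17. The methide from A5 is unsubstituted at its exocyclic carbon, small and very reactive, so enantiocontrol with a simple styrene is less secure than for aryl-substituted methides. A6 oligomerises readily under acid.
- Comparison: in step count this road is clearly ahead and the chosen plan cannot match it. The chosen plan sets against it that the C4 carbonyl is present from step 1 and that nothing is oxidised once ring A exists.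

**Alternative 3:** The cut is O1–C8a. Bromo diol A8 would be cyclised with Pd(OAc)2 and a bulky biaryl phosphine, or with CuI and a phenanthroline ligand, to chromanol A7. Oxidation of the C4 alcohol would give A3 and demethylation would give 17.
- Merits: the carbinol stereocentre of A8 can be set in an open chain by established asymmetric aldol or ketone reduction methods. Ring A is bought, every reaction type is widely used, and there is no tin or strained ring.
- Weak points: the aryl bromide is electron-rich and ortho-substituted, so oxidative addition is slow. The palladium alkoxide of a secondary benzylic alcohol can undergo β-hydride elimination, which oxidises the stereocentre away and reduces the C–Br bond. The second hydroxyl competes for the metal. Two corrections (oxidation and demethylation) follow ring closure.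
- Comparison: in robustness of individual steps this road is at least equal to the chosen plan, and it is of similar length. The chosen plan sets against it that ring A appears in the last step with its final pattern, a free C5 hydroxyl and C4 already a ketone, and that the C2–O1 bond never passes through a metal alkoxide. Selective removal of a C5 methyl group is admittedly reliable, so this advantage is one of economy in the end game, not of feasibility.

Key step: step 10

## Assumptions

- The Ti(OiPr)4/(S)-BINOL catalyst is taken to direct the diene to the Si face of aryl aldehyde 1, the sense known for the related titanium–BINOL allylation of aryl aldehydes. If the sense proves opposite, (R)-BINOL is used and nothing else changes.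
- Compounds 12 and 13 are racemic and 14 is a pair of epimers at the cyclobutenone CH. This carbon becomes the sp2 carbon C8, so its configuration is immaterial.

## Route

Step 1
Reactants: 1 3,4-dimethoxybenzaldehyde; 2 (E)-1-methoxy-3-(trimethylsilyloxy)buta-1,3-diene
Product: 4 (2S)-2-(3,4-dimethoxyphenyl)-2,3-dihydro-4H-pyran-4-one, via silyl aldol adduct 3 (not isolated)
Conditions: Ti(OiPr)4 (10 mol %), (S)-BINOL (20 mol %), 4 Å MS, Et2O, –20 °C; then TFA, CH2Cl2, 0 °C
Reagents that add atoms: none
Why: Catalytic asymmetric hetero-Diels–Alder reaction of an aryl aldehyde with a 1-alkoxy-3-siloxydiene, which under the tetravalent titanium BINOLate runs as a Mukaiyama aldol addition to silyl ether 3 followed by acid-promoted cyclisation with loss of methanol; the catalyst shields the Re face of 1, so attack on the Si face sets C2 as S.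

Step 2
Reactants: 4 (2S)-2-(3,4-dimethoxyphenyl)-2,3-dihydro-4H-pyran-4-one
Product: 5 (2S,4S)-2-(3,4-dimethoxyphenyl)-3,4-dihydro-2H-pyran-4-ol
Conditions: NaBH4, CeCl3·7H2O, MeOH, –78 → –40 °C
Reagents that add atoms: none
Why: Luche reduction: the cerium-modified borohydride adds 1,2 to the vinylogous ester and delivers hydride axially, giving the cis (4S) allylic alcohol; this centre is removed again in step 6, so any trans isomer can be carried along.

Step 3
Reactants: 5 (2S,4S)-2-(3,4-dimethoxyphenyl)-3,4-dihydro-2H-pyran-4-ol
Product: 6 (2S,4S)-2-(3,4-dimethoxyphenyl)-4-(triisopropylsilyloxy)-3,4-dihydro-2H-pyran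
Conditions: TIPSOTf, 2,6-lutidine, CH2Cl2, –78 → 0 °C
Reagents that add atoms: triisopropylsilyl trifluoromethanesulfonate (TIPSOTf), CC(C)[Si](OS(=O)(=O)C(F)(F)F)(C(C)C)C(C)C
Why: Standard base-buffered silylation of a secondary allylic alcohol; the triisopropylsilyl group has no acidic Si–CH3 hydrogens and withstands the superbase of step 4.

Step 4
Reactants: 6 (2S,4S)-2-(3,4-dimethoxyphenyl)-4-(triisopropylsilyloxy)-3,4-dihydro-2H-pyran
Product: 8 tributyl[(2S,4S)-2-(3,4-dimethoxyphenyl)-4-(triisopropylsilyloxy)-3,4-dihydro-2H-pyran-6-yl]stannane, via vinylpotassium 7 (not isolated)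
Conditions: n-BuLi, KOt-Bu, THF, –78 °C; then Bu3SnCl, –78 °C → rt
Reagents that add atoms: tributyltin chloride (Bu3SnCl), CCCC[Sn](Cl)(CCCC)CCCC
Why: α-Metalation of a cyclic enol ether (the C1 metalation of glycals) followed by tin quench: at –78 °C the superbase removes the vinylic hydrogen on the oxygen-bearing C6, the kinetically most acidic site, a preference that in glycal chemistry holds even beside benzylic ether hydrogens; vinylpotassium 7 is then stannylated in place.

Step 5
Reactants: 8 tributyl[(2S,4S)-2-(3,4-dimethoxyphenyl)-4-(triisopropylsilyloxy)-3,4-dihydro-2H-pyran-6-yl]stannane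
Product: 9 (2S,4S)-2-(3,4-dimethoxyphenyl)-6-(tributylstannyl)-3,4-dihydro-2H-pyran-4-ol
Conditions: Bu4NF, THF, 0 °C → rt
Reagents that add atoms: none
Why: Fluoride cleavage of a silyl ether; the medium is basic, so the acid-labile α-alkoxyvinylstannane and the C2 centre are untouched.

Step 6
Reactants: 9 (2S,4S)-2-(3,4-dimethoxyphenyl)-6-(tributylstannyl)-3,4-dihydro-2H-pyran-4-ol
Product: 10 (2S)-2-(3,4-dimethoxyphenyl)-6-(tributylstannyl)-2,3-dihydro-4H-pyran-4-one
Conditions: activated MnO2, CH2Cl2, rt
Reagents that add atoms: none
Why: MnO2 oxidation of an allylic alcohol under neutral heterogeneous conditions restores the vinylogous ester; in 10 the tin sits on the β-carbon of the enone, where protodestannylation is disfavoured, so the compound should tolerate purification.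

Step 7
Reactants: 11 dimethyl squarate (3,4-dimethoxycyclobut-3-ene-1,2-dione)
Product: 12 4-hydroxy-2,3-dimethoxycyclobut-2-en-1-one (racemic)
Conditions: LiAlH(Ot-Bu)3, THF, –78 → –40 °C; then pH 7 buffer
Reagents that add atoms: none
Why: Mono-reduction of a squaric ester by a bulky alkoxyaluminium hydride at low temperature, a known entry to 4-hydroxy-2,3-dialkoxycyclobutenones; the remaining carbonyl is a vinylogous ester and resists further hydride, and the neutral work-up avoids acid-induced loss of methanol to the cyclobutenedione.

Step 8
Reactants: 12 4-hydroxy-2,3-dimethoxycyclobut-2-en-1-one (racemic)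
Product: 13 4-chloro-2,3-dimethoxycyclobut-2-en-1-one (racemic)
Conditions: 1-chloro-N,N,2-trimethylprop-1-en-1-amine, CH2Cl2, 0 °C
Reagents that add atoms: 1-chloro-N,N,2-trimethylprop-1-en-1-amine, CC(C)=C(Cl)N(C)C
Why: Deoxychlorination of an alcohol by an α-chloroenamine under neutral conditions: O-imidoylation followed by chloride attack at the activated α-keto, allylic carbon gives 13 and a neutral amide, with no acid, Lewis acid or phosphine present that could ionise the product.

Step 9
Reactants: 10 (2S)-2-(3,4-dimethoxyphenyl)-6-(tributylstannyl)-2,3-dihydro-4H-pyran-4-one; 13 4-chloro-2,3-dimethoxycyclobut-2-en-1-one (racemic)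
Product: 14 4-[(2S)-2-(3,4-dimethoxyphenyl)-4-oxo-3,4-dihydro-2H-pyran-6-yl]-2,3-dimethoxycyclobut-2-en-1-one (both epimers at the cyclobutenone CH)
Conditions: Pd2(dba)3 (2.5 mol %), tri(2-furyl)phosphine (10 mol %), CuI (10 mol %), THF, rt, dark
Reagents that add atoms: none
Why: Stille coupling of a 4-chlorocyclobut-2-enone with an alkenylstannane, a known reaction type: zerovalent palladium inserts into the allylic, α-keto C–Cl bond, the α-alkoxyvinyl group is transferred from tin with CuI assistance, and reductive elimination at the unsubstituted allyl terminus keeps the vinylogous ester of the four-membered ring; room temperature keeps 14 from ring-opening.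

Step 10
Reactants: 14 4-[(2S)-2-(3,4-dimethoxyphenyl)-4-oxo-3,4-dihydro-2H-pyran-6-yl]-2,3-dimethoxycyclobut-2-en-1-one
Product: 17 (2S)-2-(3,4-dimethoxyphenyl)-5-hydroxy-6,7-dimethoxychroman-4-one, via dienylketene 15 (not isolated), via cyclohexadienone 16 (not isolated)
Conditions: toluene (0.01 M, dry, degassed), 100 °C
Reagents that add atoms: none
Why: Heating opens the cyclobutenone of 14 by a reversible conrotatory 4π electrocyclic cleavage of the bond between the carbonyl carbon and the pyranyl-bearing CH, giving a vinylketene; only isomer 15, in which the pyranyl group has rotated inward, places the pyranone C5=C6 bond next to the ketene carbon, and because the opening is reversible the unproductive outward isomer drains back through 14. Ketene 15 then closes ring A by a thermal disrotatory 6π electrocyclisation that joins the ketene carbon to pyranone C5 (the C4a–C5 bond of 17) and gives cyclohexa-2,4-dienone 16. The C4a hydrogen of 16 lies between two carbonyl groups, so enolisation to the hydrogen-bonded C5 phenol 17 is fast and irreversible and pulls all equilibria forward. The closest known reaction type is the thermal ring expansion of 4-alkenyl- and 4-arylcyclobut-2-enones to phenols, which is the second half of the Danheiser benzannulation and the deoxy counterpart of the Moore rearrangement. No stereocentre is created: C4a of 16 is transient and the epimeric cyclobutenone carbon of 14 becomes the sp2 carbon C8. Regiochemistry needs no control, since the ketene carbon can reach only pyranone C5, so the carbonyl carbon becomes C5–OH, the two methoxy carbons become C6 and C7, and the CH becomes C8. The step does need the ketene to cyclise faster than it dimerises or is captured by nucleophiles, which high dilution in dry degassed toluene should secure, and it needs the C2 configuration to survive, which the absence of acid and base should secure because the flavanone then cannot open to its chalcone.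

## Compound list

1 | 3,4-dimethoxybenzaldehyde | COc1ccc(C=O)cc1OC | starting material
2 | (E)-1-methoxy-3-(trimethylsilyloxy)buta-1,3-diene | CO/C=C/C(=C)O[Si](C)(C)C | starting material
3 | (1E,5S)-5-(3,4-dimethoxyphenyl)-1-methoxy-5-(trimethylsilyloxy)pent-1-en-3-one (not isolated) | CO/C=C/C(=O)C[C@H](O[Si](C)(C)C)c1ccc(OC)c(OC)c1 | intermediate
4 | (2S)-2-(3,4-dimethoxyphenyl)-2,3-dihydro-4H-pyran-4-one | O=C1C[C@@H](c2ccc(OC)c(OC)c2)OC=C1 | intermediate
5 | (2S,4S)-2-(3,4-dimethoxyphenyl)-3,4-dihydro-2H-pyran-4-ol | O[C@H]1C[C@@H](c2ccc(OC)c(OC)c2)OC=C1 | intermediate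
6 | (2S,4S)-2-(3,4-dimethoxyphenyl)-4-(triisopropylsilyloxy)-3,4-dihydro-2H-pyran | CC(C)[Si](C(C)C)(C(C)C)O[C@H]1C[C@@H](c2ccc(OC)c(OC)c2)OC=C1 | intermediate
7 | [(2S,4S)-2-(3,4-dimethoxyphenyl)-4-(triisopropylsilyloxy)-3,4-dihydro-2H-pyran-6-yl]potassium (not isolated) | CC(C)[Si](C(C)C)(C(C)C)O[C@H]1C[C@@H](c2ccc(OC)c(OC)c2)OC([K])=C1 | intermediate
8 | tributyl[(2S,4S)-2-(3,4-dimethoxyphenyl)-4-(triisopropylsilyloxy)-3,4-dihydro-2H-pyran-6-yl]stannane | CC(C)[Si](C(C)C)(C(C)C)O[C@H]1C[C@@H](c2ccc(OC)c(OC)c2)OC([Sn](CCCC)(CCCC)CCCC)=C1 | intermediate
9 | (2S,4S)-2-(3,4-dimethoxyphenyl)-6-(tributylstannyl)-3,4-dihydro-2H-pyran-4-ol | O[C@H]1C[C@@H](c2ccc(OC)c(OC)c2)OC([Sn](CCCC)(CCCC)CCCC)=C1 | intermediate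
10 | (2S)-2-(3,4-dimethoxyphenyl)-6-(tributylstannyl)-2,3-dihydro-4H-pyran-4-one | O=C1C[C@@H](c2ccc(OC)c(OC)c2)OC([Sn](CCCC)(CCCC)CCCC)=C1 | intermediate
11 | dimethyl squarate (3,4-dimethoxycyclobut-3-ene-1,2-dione) | COC1=C(OC)C(=O)C1=O | starting material
12 | 4-hydroxy-2,3-dimethoxycyclobut-2-en-1-one (racemic) | COC1=C(OC)C(O)C1=O | intermediate
13 | 4-chloro-2,3-dimethoxycyclobut-2-en-1-one (racemic) | COC1=C(OC)C(Cl)C1=O | intermediate
14 | 4-[(2S)-2-(3,4-dimethoxyphenyl)-4-oxo-3,4-dihydro-2H-pyran-6-yl]-2,3-dimethoxycyclobut-2-en-1-one (both epimers at the cyclobutenone CH) | COC1=C(OC)C(C1=O)C1=CC(=O)C[C@H](O1)c1ccc(OC)c(OC)c1 | intermediate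
15 | (2S)-6-[(1E)-2,3-dimethoxy-4-oxobuta-1,3-dien-1-yl]-2-(3,4-dimethoxyphenyl)-2,3-dihydro-4H-pyran-4-one (not isolated) | O=C=C(OC)/C(OC)=C\C1=CC(=O)C[C@H](O1)c1ccc(OC)c(OC)c1 | intermediate
16 | (2S)-2-(3,4-dimethoxyphenyl)-6,7-dimethoxy-2,3-dihydro-4H-chromene-4,5(4aH)-dione (either epimer at C4a, not isolated) | O=C1C(OC)=C(OC)C=C2O[C@H](c3ccc(OC)c(OC)c3)CC(=O)C12 | intermediate
17 | (2S)-2-(3,4-dimethoxyphenyl)-5-hydroxy-6,7-dimethoxychroman-4-one | COc1ccc([C@@H]2CC(=O)c3c(cc(OC)c(OC)c3O)O2)cc1OC | target

## Step count and risks

Total: 10 steps. Longest linear sequence: 8 steps (steps 1–6, 9 and 10 from 1); steps 7 and 8 are a two-step side branch from 11.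

**Step 10 (key step).** The vinylketene may be diverted by dimerisation or by capture through the phenolic product or traces of water, and the flavanone, being formed hot, may lose C2 configuration through reversible opening to the chalcone. The fallback is the hydroxy variant of the ring expansion in the silyl ether series, where a C4 hydroxyl on the cyclobutenone rotates outward and forces the pyranyl group inward, and where no flavanone is heated. It sets out from 6 and 11 and returns at 17.
- Enol ether 6 is metalated as in step 4 and the anion 7 is added to the carbonyl of squarate 11 at –78 °C to give 4-hydroxy-4-[(2S,4S)-2-(3,4-dimethoxyphenyl)-4-(triisopropylsilyloxy)-3,4-dihydro-2H-pyran-6-yl]-2,3-dimethoxycyclobut-2-en-1-one F1.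
- Heating F1 in toluene should give the hydroquinone (2S,4S)-2-(3,4-dimethoxyphenyl)-6,7-dimethoxy-4-(triisopropylsilyloxy)chromane-5,8-diol F2.
- The C8 hydroxyl of F2 is less hindered than the C5 hydroxyl, which sits beside the silyloxy-bearing C4. It is triflated with PhNTf2 and Et3N to give (2S,4S)-2-(3,4-dimethoxyphenyl)-5-hydroxy-6,7-dimethoxy-4-(triisopropylsilyloxy)chroman-8-yl trifluoromethanesulfonate F3.
- Reduction of the triflate with Pd(OAc)2, 1,1'-bis(diphenylphosphino)ferrocene, HCO2H and Et3N gives (2S,4S)-2-(3,4-dimethoxyphenyl)-6,7-dimethoxy-4-(triisopropylsilyloxy)chroman-5-ol F4.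
- Bu4NF gives (2S,4S)-2-(3,4-dimethoxyphenyl)-6,7-dimethoxychromane-4,5-diol F5, and MnO2 oxidation of its benzylic alcohol gives 17.

**Step 8.** The C4–Cl bond may ionise, after which chloride can demethylate the resulting oxocarbenium ion (loss of chloromethane and collapse to the methoxycyclobutenedione) or return at C2 (allylic transposition). The fallback removes halide from the sequence. It sets out from 12 and returns at 14. Alcohol 12 is acylated with methyl chloroformate and pyridine to give 2,3-dimethoxy-4-oxocyclobut-2-en-1-yl methyl carbonate F6. F6 is coupled with stannane 10 under Pd2(dba)3 and tri(2-furyl)phosphine without added halide. Ionisation by zerovalent palladium with loss of CO2 gives the same η3-oxocyclobutenyl palladium species as in step 9, and the methoxide set free activates the stannane.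

**Step 9.** Transmetalation of the carbonyl-deactivated stannane 10 may be slow, so that decomposition of 13 or of the palladium intermediate, homocoupling and uncontrolled early ring expansion compete. The fallback changes the order of events so that the electron-rich stannane is coupled. It sets out from 8 and 13 and returns at 17. Coupling of 8 with 13 under the conditions of step 9 gives 4-[(2S,4S)-2-(3,4-dimethoxyphenyl)-4-(triisopropylsilyloxy)-3,4-dihydro-2H-pyran-6-yl]-2,3-dimethoxycyclobut-2-en-1-one F7. Ring expansion in toluene at 100 °C gives the silyl ether F4, and Bu4NF to the diol F5 followed by MnO2 gives 17.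

**Step 4.** The superbase may also remove the benzylic C2 hydrogen (loss of configuration, Wittig-type rearrangement or ring cleavage) or metalate the dimethoxyphenyl ring. The fallback makes the C6–Sn bond from a lactone carbonyl without any vinylic deprotonation. It sets out from 1 and returns at 8.
- Vinylogous Mukaiyama aldol addition of 1-methoxy-1,3-bis(trimethylsilyloxy)buta-1,3-diene to 1 with Ti(OiPr)4/(S)-BINOL gives methyl (5S)-5-(3,4-dimethoxyphenyl)-5-hydroxy-3-oxopentanoate F8.
- Evans–Saksena reduction with Me4NBH(OAc)3 gives the anti diol methyl (3S,5S)-5-(3,4-dimethoxyphenyl)-3,5-dihydroxypentanoate F9.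
- Acid-catalysed lactonisation gives the cis lactone (4S,6S)-6-(3,4-dimethoxyphenyl)-4-hydroxytetrahydro-2H-pyran-2-one F10.
- Silylation with TIPSOTf and 2,6-lutidine gives (4S,6S)-6-(3,4-dimethoxyphenyl)-4-(triisopropylsilyloxy)tetrahydro-2H-pyran-2-one F11.
- Enolisation with KN(SiMe3)2 and trapping with (PhO)2P(O)Cl at –78 °C gives the ketene acetal phosphate (2S,4S)-2-(3,4-dimethoxyphenyl)-4-(triisopropylsilyloxy)-3,4-dihydro-2H-pyran-6-yl diphenyl phosphate F12.
- Pd(PPh3)4, Bu3SnSnBu3 and LiCl in THF convert F12 into stannane 8.

## Further compounds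

F1 | step 10 | 4-hydroxy-4-[(2S,4S)-2-(3,4-dimethoxyphenyl)-4-(triisopropylsilyloxy)-3,4-dihydro-2H-pyran-6-yl]-2,3-dimethoxycyclobut-2-en-1-one | COC1=C(OC)C(O)(C1=O)C1=C[C@@H](O[Si](C(C)C)(C(C)C)C(C)C)C[C@H](O1)c1ccc(OC)c(OC)c1
F2 | step 10 | (2S,4S)-2-(3,4-dimethoxyphenyl)-6,7-dimethoxy-4-(triisopropylsilyloxy)chromane-5,8-diol | COc1ccc([C@@H]2C[C@H](O[Si](C(C)C)(C(C)C)C(C)C)c3c(O)c(OC)c(OC)c(O)c3O2)cc1OC
F3 | step 10 | (2S,4S)-2-(3,4-dimethoxyphenyl)-5-hydroxy-6,7-dimethoxy-4-(triisopropylsilyloxy)chroman-8-yl trifluoromethanesulfonate | COc1ccc([C@@H]2C[C@H](O[Si](C(C)C)(C(C)C)C(C)C)c3c(O)c(OC)c(OC)c(OS(=O)(=O)C(F)(F)F)c3O2)cc1OC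
F4 | step 10 | (2S,4S)-2-(3,4-dimethoxyphenyl)-6,7-dimethoxy-4-(triisopropylsilyloxy)chroman-5-ol | COc1ccc([C@@H]2C[C@H](O[Si](C(C)C)(C(C)C)C(C)C)c3c(O)c(OC)c(OC)cc3O2)cc1OC
F5 | step 10 | (2S,4S)-2-(3,4-dimethoxyphenyl)-6,7-dimethoxychromane-4,5-diol | COc1ccc([C@@H]2C[C@H](O)c3c(O)c(OC)c(OC)cc3O2)cc1OC
F6 | step 8 | 2,3-dimethoxy-4-oxocyclobut-2-en-1-yl methyl carbonate (racemic) | COC(=O)OC1C(OC)=C(OC)C1=O
F7 | step 9 | 4-[(2S,4S)-2-(3,4-dimethoxyphenyl)-4-(triisopropylsilyloxy)-3,4-dihydro-2H-pyran-6-yl]-2,3-dimethoxycyclobut-2-en-1-one | COC1=C(OC)C(C1=O)C1=C[C@@H](O[Si](C(C)C)(C(C)C)C(C)C)C[C@H](O1)c1ccc(OC)c(OC)c1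
F8 | step 4 | methyl (5S)-5-(3,4-dimethoxyphenyl)-5-hydroxy-3-oxopentanoate | COC(=O)CC(=O)C[C@H](O)c1ccc(OC)c(OC)c1
F9 | step 4 | methyl (3S,5S)-5-(3,4-dimethoxyphenyl)-3,5-dihydroxypentanoate | COC(=O)C[C@@H](O)C[C@H](O)c1ccc(OC)c(OC)c1
F10 | step 4 | (4S,6S)-6-(3,4-dimethoxyphenyl)-4-hydroxytetrahydro-2H-pyran-2-one | O[C@H]1C[C@@H](c2ccc(OC)c(OC)c2)OC(=O)C1
F11 | step 4 | (4S,6S)-6-(3,4-dimethoxyphenyl)-4-(triisopropylsilyloxy)tetrahydro-2H-pyran-2-one | CC(C)[Si](C(C)C)(C(C)C)O[C@H]1C[C@@H](c2ccc(OC)c(OC)c2)OC(=O)C1
F12 | step 4 | (2S,4S)-2-(3,4-dimethoxyphenyl)-4-(triisopropylsilyloxy)-3,4-dihydro-2H-pyran-6-yl diphenyl phosphate | CC(C)[Si](C(C)C)(C(C)C)O[C@H]1C[C@@H](c2ccc(OC)c(OC)c2)OC(OP(=O)(Oc3ccccc3)Oc3ccccc3)=C1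
A1 | alternative 1 | (2S)-4-(tert-butyldimethylsilyloxy)-2-(3,4-dimethoxyphenyl)-5,6,7-trimethoxy-2H-chromene | COc1ccc([C@@H]2C=C(O[Si](C)(C)C(C)(C)C)c3c(cc(OC)c(OC)c3OC)O2)cc1OC
A2 | alternative 1 | tert-butyl{[1-(2-{[(1S)-1-(3,4-dimethoxyphenyl)prop-2-en-1-yl]oxy}-4,5,6-trimethoxyphenyl)ethenyl]oxy}dimethylsilane | C=C[C@H](Oc1cc(OC)c(OC)c(OC)c1C(=C)O[Si](C)(C)C(C)(C)C)c1ccc(OC)c(OC)c1
A3 | alternative 1 | (2S)-2-(3,4-dimethoxyphenyl)-5,6,7-trimethoxychroman-4-one | COc1ccc([C@@H]2CC(=O)c3c(cc(OC)c(OC)c3OC)O2)cc1OC
A4 | alternative 2 | (2S)-2-(3,4-dimethoxyphenyl)-5,6,7-trimethoxychroman | COc1ccc([C@@H]2CCc3c(cc(OC)c(OC)c3OC)O2)cc1OC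
A5 | alternative 2 | 2-(hydroxymethyl)-3,4,5-trimethoxyphenol | OCc1c(O)cc(OC)c(OC)c1OC
A6 | alternative 2 | 3,4-dimethoxystyrene | C=Cc1ccc(OC)c(OC)c1
A7 | alternative 3 | (2S)-2-(3,4-dimethoxyphenyl)-5,6,7-trimethoxychroman-4-ol (either epimer at C4) | COc1ccc([C@@H]2CC(O)c3c(cc(OC)c(OC)c3OC)O2)cc1OC
A8 | alternative 3 | (1S)-3-(6-bromo-2,3,4-trimethoxyphenyl)-1-(3,4-dimethoxyphenyl)propane-1,3-diol (either epimer at C3) | COc1ccc([C@@H](O)CC(O)c2c(Br)cc(OC)c(OC)c2OC)cc1OC
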